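Compound numbers 1 to 22 are fixed by the steps below and are used throughout. Atom labels follow isoflavone numbering: O1, C2, C3, C4, C4a, C5 to C8 and C8a in rings C and A, and C1' to C6' in ring B.

## Analysis of the target

The target is a 5,7,2',4'-tetrahydroxyisoflavone in which ring A is fused to the pyranone ring C and ring B sits on C3; a 3-hydroxy-3-methylbutyl chain is on C6 and a prenyl group on C3'. It has no stereocentre and no stereogenic double bond, so the task is one of regiochemistry and functional group tolerance. Ring A carries a substituent on every carbon except C8, and ring B has four neighbouring substituents with the prenyl group wedged between two oxygens. The prenyl alkene lies next to two phenols and closes to a dimethylchroman under acid, and the tertiary alcohol, two carbons from C6, would do the same with O5 or O7, or eliminate. The pyranone opens at C2 with hydroxide and the free tetraphenol is easily oxidised, so the last deprotection can use neither acid nor hydrogenation nor hot aqueous base. The strategy rests on one feature of ring A: O5 and O7 flank C6 and O1 is para to C6. The phenol that delivers O1 (compound 8) is therefore symmetric about the O1–C6 axis, and either of its two ortho carbons can become C4a.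

## Retrosynthetic reasoning

Target 22 is traced back to the tetra-O-allyl isoflavone acetate 20 by cutting four O–allyl bonds and the acetate. Allyl ethers leave under zerovalent palladium without acid or hydrogen, which the prenyl group and the tertiary alcohol require. The acetate is needed because the ring closure uses an acid anhydride, which would turn a free tertiary alcohol into a far more ionisable ester. The forward reaction must remove five groups in one operation, through the tetraphenol acetate 21, without opening the pyranone.

Isoflavone 20 is cut at C4–C4a, giving the aryloxyacrylic acid 18. This bond is chosen because the ring A part of 18 is symmetric, so the acylation has only one possible outcome on ring A. Cutting O1–C8a or C3–C1' would need a halogen at one particular carbon of a ring that otherwise has no such bias. The forward reaction is an intramolecular acylation through the mixed anhydride 19, run without a strong Lewis acid.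

Acid 18 comes from hydroxy acid 16 by acetylation, through mixed anhydride 17, and 16 comes from ethyl ester 15 by saponification. The acetate is put on after the saponification because hydroxide would not tell a tertiary acetate from the hindered, electron-rich ester of 15.

Ester 15 is cut at the O1–C2 bond into phenol 8 and enol tosylate 14. This divides the molecule into two halves of similar size, each carrying one aromatic ring with all its substituents. The forward reaction is an addition–elimination of the phenoxide on a vinylogous sulfonic ester, and it must go through oxygen rather than through a ring carbon.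

Tosylate 14 comes from the enol 13, and 13 from aldehyde 12. The aldehyde carbon of 12 becomes C2, and a two-carbon diazo ester supplies C3 and C4. The C2–C3 bond forms by addition and the C3–C1' bond by migration of the aryl group. This replaces a multistep homologation to an arylacetic ester followed by formylation.

Aldehyde 12 is the bis-allyl ether of 11, and 11 is cut at the C3'–CH2 bond into 9 and 10. The prenyl group is put on first, on the cheapest material, because direct C-alkylation between two phenoxide oxygens is short but not selective.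

Phenol 8 comes from tosylate 7 by cleavage of the sulfonate. The chain of 7 is cut at the methyl–carbinol bond to ketone 6, then back through enone 5 to aldehyde 4, whose formyl carbon is the benzylic carbon of the chain. Aldehyde 4 comes from 2 and 3, and 2 from 1. The formyl carbon of 1 already sits between two oxygens and para to the third, which is exactly the place of C6. The only differentiation needed is at the oxygen para to the formyl group, and a sulfonate is chosen there because it does not migrate and survives the chain-building steps.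

## Alternatives that were turned down

Alternative 1: Ring A would be built last, on a finished pyranone. The disconnections are C7–C8 and C5–C6. In the forward step the dienolate of the 2-methyl group of pyranone ester A2 would open lactone A3, and the new carbonyl would then condense through its C6 enolate with the neighbouring ester and aromatise to A1. In its favour, it assembles the fully substituted ring A, with the tertiary alcohol already in place, in one operation and needs no differentiation of the ring A oxygens. On step count and on that point it is stronger than the chosen route. Against it, the dienolate may simply deprotonate A3. After the lactone opening, the more acidic α-position is on the C8 side, not the C6 side that has to react. C6 of A2 (the later C2) is a Michael acceptor. A2 itself needs several steps. A1 still carries acetal protecting groups next to the prenyl group, so the route ends with an acid treatment, which is the condition under which the target closes to chromans. The chosen route offers bond formations of well-known types, a regiochemistry fixed by symmetry, and an end game free of acid.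

Alternative 2: Ring B would be built by benzannulation. The disconnections are C5'–C6', C2'–C3', C4'–C5' and C1'–C2'. Photochemical Wolff rearrangement of diazo enone A5 would give a vinylketene that adds siloxyalkyne A6, and ring opening and electrocyclisation would give phenol A4. In its favour, A6 places the prenyl group between the two oxygens without any regiochemical question. That is better than step 7 of the chosen route, which is short but unselective. Against it, the effort goes into the easier ring. The whole ring A chromone with its C6 chain must be made first, carried on to A5 and then through a photoreaction, in which the chromone is itself a chromophore. A6 is sensitive and needs its own synthesis. A4 again ends with acid-labile acetal groups on the oxygens next to the tertiary alcohol. The chosen route makes ring B in four steps from 9 and accepts a modest first step on cheap material.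

Alternative 3: Ring C would be closed at O1–C8a. In the forward step the enol oxygen of the α-hydroxymethylene ketone A8 would be joined to the brominated ring A carbon with CuI, 1,10-phenanthroline and Cs2CO3 (Ullmann-type O-arylation), giving A7. In its favour, the closure runs under mild base, so the prenyl group is in no danger during ring formation. On that point it is stronger than an acid-mediated acylation. Against it, the bromine must sit on one particular carbon of ring A, so the symmetry of the ring is given up and a fully differentiated, brominated aryl ketone is needed. The C4–C4a bond still has to be made, only earlier and intermolecularly, before a formylation supplies C2. A7 carries four acetal groups that need acid at the end. The chosen route needs no halogen handle, draws its regiochemistry from symmetry, and removes its protecting groups with zerovalent palladium and methoxide.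

Key step: step 14

Remark on the chemistry: the double-bond geometry of 14 to 19 is not decisive, because the acidic ring closure equilibrates the push–pull alkene. These compounds are drawn and named as the Z isomers expected from a lithium-chelated enolate and substitution with retention.

## Route

Step 1
Reactants: 1 2,4,6-trihydroxybenzaldehyde
Product: 2 4-formyl-3,5-dihydroxyphenyl 4-methylbenzenesulfonate
Conditions: TsCl (1.0 equiv), K2CO3 (1.05 equiv), acetone, 0 °C to rt
Reagents that add atoms: 4-methylbenzenesulfonyl chloride, Cc1ccc(cc1)S(=O)(=O)Cl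
Why: O-Sulfonylation of a phenoxide; the hydroxyl para to the formyl group is the most acidic and is not held in a hydrogen bond to the carbonyl, so one equivalent of carbonate should ionise it first. A sulfonate, unlike an acyl group, does not migrate to the neighbouring oxygens in the next step.

Step 2
Reactants: 2 4-formyl-3,5-dihydroxyphenyl 4-methylbenzenesulfonate; 3 allyl bromide
Product: 4 4-formyl-3,5-bis(prop-2-enyloxy)phenyl 4-methylbenzenesulfonate
Conditions: allyl bromide (2.5 equiv), K2CO3, DMF, 50 °C
Reagents that add atoms: allyl bromide (second equivalent of 3), C=CCBr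
Why: Twofold Williamson etherification; each of the two remaining phenols takes up one allyl group, so two equivalents of the bromide are consumed. A temperature of 50 °C is far below that of an aromatic Claisen rearrangement and the aryl sulfonate is inert to carbonate.

Step 3
Reactants: 4 4-formyl-3,5-bis(prop-2-enyloxy)phenyl 4-methylbenzenesulfonate
Product: 5 4-[(E)-3-oxobut-1-enyl]-3,5-bis(prop-2-enyloxy)phenyl 4-methylbenzenesulfonate
Conditions: (MeO)2P(O)CH2C(O)CH3, NaH, THF, 0 to 40 °C
Reagents that add atoms: dimethyl (2-oxopropyl)phosphonate, CC(=O)CP(=O)(OC)OC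
Why: Horner–Wadsworth–Emmons olefination with a stabilised ketophosphonate anion should give the E enone. The aldehyde has no α-hydrogen, and hydroxide, which could attack the sulfonate in an aldol condensation with acetone, is avoided.

Step 4
Reactants: 5 4-[(E)-3-oxobut-1-enyl]-3,5-bis(prop-2-enyloxy)phenyl 4-methylbenzenesulfonate
Product: 6 4-(3-oxobutyl)-3,5-bis(prop-2-enyloxy)phenyl 4-methylbenzenesulfonate
Conditions: [(Ph3P)CuH]6 (5 mol %), PhMe2SiH, t-BuOH, toluene, rt
Reagents that add atoms: none
Why: Copper hydride conjugate reduction: hydride goes to the β-carbon of the enone, t-BuOH protonates the copper enolate and the silane regenerates CuH. The isolated alkenes of the allyl ethers and the aryl sulfonate are not reduced, which a catalytic hydrogenation could not guarantee.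

Step 5
Reactants: 6 4-(3-oxobutyl)-3,5-bis(prop-2-enyloxy)phenyl 4-methylbenzenesulfonate
Product: 7 4-(3-hydroxy-3-methylbutyl)-3,5-bis(prop-2-enyloxy)phenyl 4-methylbenzenesulfonate
Conditions: MeMgBr (1.2 equiv), THF, −20 to 0 °C; aq. NH4Cl
Reagents that add atoms: methylmagnesium bromide, C[Mg]Br
Why: Grignard 1,2-addition to a methyl ketone gives the tertiary alcohol. Any attack of the reagent at the sulfonate sulfur would only anticipate the cleavage of step 6.

Step 6
Reactants: 7 4-(3-hydroxy-3-methylbutyl)-3,5-bis(prop-2-enyloxy)phenyl 4-methylbenzenesulfonate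
Product: 8 4-(3-hydroxy-3-methylbutyl)-3,5-bis(prop-2-enyloxy)phenol
Conditions: KOH, dioxane/H2O, 90 °C; then dilute HCl to pH 6
Reagents that add atoms: none
Why: Alkaline hydrolysis of an aryl sulfonate by attack of hydroxide at sulfur; allyl aryl ethers and the tertiary alcohol are stable to aqueous hydroxide. Dioxane is used in place of an alcohol so that no alkyl tosylate forms that could O-alkylate the phenoxide.

Step 7
Reactants: 9 2,4-dihydroxybenzaldehyde; 10 prenyl bromide
Product: 11 2,4-dihydroxy-3-(3-methylbut-2-enyl)benzaldehyde
Conditions: KOH (10 % aq.), 0 °C to rt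
Reagents that add atoms: none
Why: C-Alkylation of a resorcinol dianion in water: the carbon between the two phenoxide oxygens is the most nucleophilic ring position and water disfavours O-alkylation. The 5-prenyl and O-prenyl isomers are expected as well and are removed by chromatography, which is accepted on the first step of a cheap material.

Step 8
Reactants: 11 2,4-dihydroxy-3-(3-methylbut-2-enyl)benzaldehyde; 3 allyl bromide
Product: 12 3-(3-methylbut-2-enyl)-2,4-bis(prop-2-enyloxy)benzaldehyde
Conditions: allyl bromide (3 equiv), K2CO3, DMF, 50 °C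
Reagents that add atoms: allyl bromide (second equivalent of 3), C=CCBr
Why: Twofold Williamson etherification, one allyl group for each phenol, so two equivalents of the bromide end up in the product. The chelated and hindered 2-hydroxyl is the slower one and is the reason for the excess of bromide and the mild warming.

Step 9
Reactants: 12 3-(3-methylbut-2-enyl)-2,4-bis(prop-2-enyloxy)benzaldehyde
Product: 13 ethyl (Z)-3-hydroxy-2-[3-(3-methylbut-2-enyl)-2,4-bis(prop-2-enyloxy)phenyl]prop-2-enoate
Conditions: N2CHCO2Et, HBF4·OEt2 (10 mol %), CH2Cl2, −78 °C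
Reagents that add atoms: ethyl diazoacetate, CCOC(=O)C=[N+]=[N-]
Why: Brønsted acid catalysed reaction of an aromatic aldehyde with a diazoacetate with 1,2-aryl shift: the diazo carbon adds to the protonated aldehyde and the aryl group migrates to it as dinitrogen leaves, giving the α-formyl ester as its hydrogen-bonded Z enol. An ortho,para-dialkoxyphenyl group migrates readily, which should suppress the hydride shift to the β-keto ester. The step provides C2, C3 and C4 of the pyranone at once.

Step 10
Reactants: 13 ethyl (Z)-3-hydroxy-2-[3-(3-methylbut-2-enyl)-2,4-bis(prop-2-enyloxy)phenyl]prop-2-enoate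
Product: 14 ethyl (Z)-2-[3-(3-methylbut-2-enyl)-2,4-bis(prop-2-enyloxy)phenyl]-3-(4-methylphenylsulfonyloxy)prop-2-enoate
Conditions: TsCl, N-methylimidazole, LiOH, THF, 0 °C
Reagents that add atoms: 4-methylbenzenesulfonyl chloride, Cc1ccc(cc1)S(=O)(=O)Cl
Why: O-Sulfonylation of the lithium enolate by the sulfonylimidazolium ion; chelation of lithium between the enolate oxygen and the ester carbonyl should fix the Z geometry. The enol tosylate is a vinylogous mixed anhydride ready for addition–elimination.

Step 11
Reactants: 8 4-(3-hydroxy-3-methylbutyl)-3,5-bis(prop-2-enyloxy)phenol; 14 ethyl (Z)-2-[3-(3-methylbut-2-enyl)-2,4-bis(prop-2-enyloxy)phenyl]-3-(4-methylphenylsulfonyloxy)prop-2-enoate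
Product: 15 ethyl (Z)-3-[4-(3-hydroxy-3-methylbutyl)-3,5-bis(prop-2-enyloxy)phenoxy]-2-[3-(3-methylbut-2-enyl)-2,4-bis(prop-2-enyloxy)phenyl]prop-2-enoate
Conditions: Cs2CO3, MeCN, rt to 40 °C
Reagents that add atoms: none
Why: Nucleophilic vinylic substitution by addition–elimination: the caesium phenoxide adds at the β-carbon of the acrylate and the ester enolate expels tosylate, with retention expected. A polar aprotic solvent favours attack through oxygen, and the tertiary alcohol is not acidic enough to compete.

Step 12
Reactants: 15 ethyl (Z)-3-[4-(3-hydroxy-3-methylbutyl)-3,5-bis(prop-2-enyloxy)phenoxy]-2-[3-(3-methylbut-2-enyl)-2,4-bis(prop-2-enyloxy)phenyl]prop-2-enoate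
Product: 16 (Z)-3-[4-(3-hydroxy-3-methylbutyl)-3,5-bis(prop-2-enyloxy)phenoxy]-2-[3-(3-methylbut-2-enyl)-2,4-bis(prop-2-enyloxy)phenyl]prop-2-enoic acid
Conditions: LiOH, THF/H2O, 40 °C; then 1 M HCl to pH 3, 0 °C
Reagents that add atoms: none
Why: Saponification of the ethyl ester; the carboxylate, once formed, resists conjugate attack, and methanol is left out so that methoxide cannot displace the aryloxy group. The acetate is introduced only after this step because hydroxide would not distinguish a tertiary acetate from this hindered ester.

Step 13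
Reactants: 16 (Z)-3-[4-(3-hydroxy-3-methylbutyl)-3,5-bis(prop-2-enyloxy)phenoxy]-2-[3-(3-methylbut-2-enyl)-2,4-bis(prop-2-enyloxy)phenyl]prop-2-enoic acid
Product: 18 (Z)-3-[4-(3-acetoxy-3-methylbutyl)-3,5-bis(prop-2-enyloxy)phenoxy]-2-[3-(3-methylbut-2-enyl)-2,4-bis(prop-2-enyloxy)phenyl]prop-2-enoic acid, via acetic mixed anhydride 17 (not isolated)
Conditions: Ac2O, DMAP (cat.), pyridine, CH2Cl2, rt; then H2O/THF, rt
Reagents that add atoms: acetic anhydride, CC(=O)OC(C)=O
Why: DMAP-catalysed acetylation of the tertiary alcohol. The carboxylic acid is acetylated as well to mixed anhydride 17, which water and pyridine cleave at the more electrophilic acetyl carbonyl during work-up to return the acid.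

Step 14
Reactants: 18 (Z)-3-[4-(3-acetoxy-3-methylbutyl)-3,5-bis(prop-2-enyloxy)phenoxy]-2-[3-(3-methylbut-2-enyl)-2,4-bis(prop-2-enyloxy)phenyl]prop-2-enoic acid
Product: 20 4-[3-[3-(3-methylbut-2-enyl)-2,4-bis(prop-2-enyloxy)phenyl]-4-oxo-5,7-bis(prop-2-enyloxy)chromen-6-yl]-2-methylbutan-2-yl acetate, via acyl trifluoroacetate 19 (not isolated)
Conditions: TFAA (1.2 equiv), CH2Cl2, 0 °C to rt; then aq. NaHCO3
Reagents that add atoms: none
Why: Trifluoroacetic anhydride converts the acid into the acyl trifluoroacetate 19, which reacts, helped by the trifluoroacetic acid set free, as an acylium ion stabilised by the enol ether oxygen. This electrophile attacks the ring A carbon that is ortho to the enol ether oxygen, ortho to one allyloxy group and para to the other, and loss of a proton gives the pyranone; this is an intramolecular Friedel–Crafts acylation, the known way from 3-aryloxyacrylic acids to chromones, run here through a mixed anhydride as is done for phloroglucinol-type ethers. Ring C closes as a six-membered ring by electrophilic aromatic substitution, with the new carbonyl exocyclic to the bond formed (6-exo closure at the acyl carbon), and no stereocentre is created. The regiochemistry on ring A is fixed by the substrate, because the 4-alkyl-3,5-bis(allyloxy)phenyl ether is symmetric and its two ortho carbons are the same, so only the 6-alkyl isoflavone can form. Attack on ring B would close a four-membered ring and is excluded, and intermolecular trifluoroacetylation of the electron-rich rings is held back by using little more than one equivalent of anhydride at 0 °C. If some E acid is present, reversible protonation at C3 or addition of trifluoroacetate at C2 lets the push–pull alkene rotate, so both isomers should converge. No strong Lewis acid is present, and in dilute CH2Cl2 the acid formed should leave the prenyl alkene, the allyl ethers and the tertiary acetate intact, the acetate being far less prone to ionise than a trifluoroacetate on the free alcohol would be.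

Step 15
Reactants: 20 4-[3-[3-(3-methylbut-2-enyl)-2,4-bis(prop-2-enyloxy)phenyl]-4-oxo-5,7-bis(prop-2-enyloxy)chromen-6-yl]-2-methylbutan-2-yl acetate
Product: 22 3-[2,4-dihydroxy-3-(3-methylbut-2-enyl)phenyl]-5,7-dihydroxy-6-(3-hydroxy-3-methylbutyl)chromen-4-one, via tetraphenol acetate 21 (not isolated)
Conditions: Pd(PPh3)4 (10 mol %), K2CO3, MeOH/THF, rt, argon; then NaOMe, 40 °C; AcOH
Reagents that add atoms: none
Why: Zerovalent palladium ionises the four aryl allyl ethers and methanol in large excess captures the allyl fragments (Tsuji–Trost deallylation), so the phenols are freed without acid or hydrogen. Methoxide then transesterifies the tertiary acetate, which carbonate alone would cleave too slowly. By then the substrate is a polyphenoxide, which protects the pyranone against attack at C2, and exclusion of air with an acetic acid quench protects the tetraphenol.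

## Compound list

1 | 2,4,6-trihydroxybenzaldehyde | O=Cc1c(O)cc(O)cc1O | starting material
2 | 4-formyl-3,5-dihydroxyphenyl 4-methylbenzenesulfonate | O=Cc1c(O)cc(OS(=O)(=O)c2ccc(C)cc2)cc1O | intermediate
3 | allyl bromide (3-bromoprop-1-ene) | C=CCBr | starting material
4 | 4-formyl-3,5-bis(prop-2-enyloxy)phenyl 4-methylbenzenesulfonate | O=Cc1c(OCC=C)cc(OS(=O)(=O)c2ccc(C)cc2)cc1OCC=C | intermediate
5 | 4-[(E)-3-oxobut-1-enyl]-3,5-bis(prop-2-enyloxy)phenyl 4-methylbenzenesulfonate | CC(=O)/C=C/c1c(OCC=C)cc(OS(=O)(=O)c2ccc(C)cc2)cc1OCC=C | intermediate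
6 | 4-(3-oxobutyl)-3,5-bis(prop-2-enyloxy)phenyl 4-methylbenzenesulfonate | CC(=O)CCc1c(OCC=C)cc(OS(=O)(=O)c2ccc(C)cc2)cc1OCC=C | intermediate
7 | 4-(3-hydroxy-3-methylbutyl)-3,5-bis(prop-2-enyloxy)phenyl 4-methylbenzenesulfonate | CC(C)(O)CCc1c(OCC=C)cc(OS(=O)(=O)c2ccc(C)cc2)cc1OCC=C | intermediate
8 | 4-(3-hydroxy-3-methylbutyl)-3,5-bis(prop-2-enyloxy)phenol | CC(C)(O)CCc1c(OCC=C)cc(O)cc1OCC=C | intermediate
9 | 2,4-dihydroxybenzaldehyde | O=Cc1ccc(O)cc1O | starting material
10 | prenyl bromide (1-bromo-3-methylbut-2-ene) | CC(C)=CCBr | starting material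
11 | 2,4-dihydroxy-3-(3-methylbut-2-enyl)benzaldehyde | CC(C)=CCc1c(O)ccc(C=O)c1O | intermediate
12 | 3-(3-methylbut-2-enyl)-2,4-bis(prop-2-enyloxy)benzaldehyde | CC(C)=CCc1c(OCC=C)ccc(C=O)c1OCC=C | intermediate
13 | ethyl (Z)-3-hydroxy-2-[3-(3-methylbut-2-enyl)-2,4-bis(prop-2-enyloxy)phenyl]prop-2-enoate | O/C=C(/c1ccc(OCC=C)c(CC=C(C)C)c1OCC=C)C(=O)OCC | intermediate
14 | ethyl (Z)-2-[3-(3-methylbut-2-enyl)-2,4-bis(prop-2-enyloxy)phenyl]-3-(4-methylphenylsulfonyloxy)prop-2-enoate | Cc1ccc(cc1)S(=O)(=O)O/C=C(/c1ccc(OCC=C)c(CC=C(C)C)c1OCC=C)C(=O)OCC | intermediate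
15 | ethyl (Z)-3-[4-(3-hydroxy-3-methylbutyl)-3,5-bis(prop-2-enyloxy)phenoxy]-2-[3-(3-methylbut-2-enyl)-2,4-bis(prop-2-enyloxy)phenyl]prop-2-enoate | C=CCOc1cc(O/C=C(/c2ccc(OCC=C)c(CC=C(C)C)c2OCC=C)C(=O)OCC)cc(OCC=C)c1CCC(C)(C)O | intermediate
16 | (Z)-3-[4-(3-hydroxy-3-methylbutyl)-3,5-bis(prop-2-enyloxy)phenoxy]-2-[3-(3-methylbut-2-enyl)-2,4-bis(prop-2-enyloxy)phenyl]prop-2-enoic acid | C=CCOc1cc(O/C=C(/c2ccc(OCC=C)c(CC=C(C)C)c2OCC=C)C(=O)O)cc(OCC=C)c1CCC(C)(C)O | intermediate
17 | acetic (Z)-3-[4-(3-acetoxy-3-methylbutyl)-3,5-bis(prop-2-enyloxy)phenoxy]-2-[3-(3-methylbut-2-enyl)-2,4-bis(prop-2-enyloxy)phenyl]prop-2-enoic anhydride | C=CCOc1cc(O/C=C(/c2ccc(OCC=C)c(CC=C(C)C)c2OCC=C)C(=O)OC(C)=O)cc(OCC=C)c1CCC(C)(C)OC(C)=O | intermediate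
18 | (Z)-3-[4-(3-acetoxy-3-methylbutyl)-3,5-bis(prop-2-enyloxy)phenoxy]-2-[3-(3-methylbut-2-enyl)-2,4-bis(prop-2-enyloxy)phenyl]prop-2-enoic acid | C=CCOc1cc(O/C=C(/c2ccc(OCC=C)c(CC=C(C)C)c2OCC=C)C(=O)O)cc(OCC=C)c1CCC(C)(C)OC(C)=O | intermediate
19 | (Z)-3-[4-(3-acetoxy-3-methylbutyl)-3,5-bis(prop-2-enyloxy)phenoxy]-2-[3-(3-methylbut-2-enyl)-2,4-bis(prop-2-enyloxy)phenyl]prop-2-enoic trifluoroacetic anhydride | C=CCOc1cc(O/C=C(/c2ccc(OCC=C)c(CC=C(C)C)c2OCC=C)C(=O)OC(=O)C(F)(F)F)cc(OCC=C)c1CCC(C)(C)OC(C)=O | intermediate
20 | 4-[3-[3-(3-methylbut-2-enyl)-2,4-bis(prop-2-enyloxy)phenyl]-4-oxo-5,7-bis(prop-2-enyloxy)chromen-6-yl]-2-methylbutan-2-yl acetate | C=CCOc1cc2occ(-c3ccc(OCC=C)c(CC=C(C)C)c3OCC=C)c(=O)c2c(OCC=C)c1CCC(C)(C)OC(C)=O | intermediate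
21 | 4-[3-[2,4-dihydroxy-3-(3-methylbut-2-enyl)phenyl]-5,7-dihydroxy-4-oxochromen-6-yl]-2-methylbutan-2-yl acetate | CC(C)=CCc1c(O)ccc(-c2coc3cc(O)c(CCC(C)(C)OC(C)=O)c(O)c3c2=O)c1O | intermediate
22 | 3-[2,4-dihydroxy-3-(3-methylbut-2-enyl)phenyl]-5,7-dihydroxy-6-(3-hydroxy-3-methylbutyl)chromen-4-one (CNP0076924.0) | CC(C)=CCc1c(O)ccc(-c2coc3cc(O)c(CCC(C)(C)O)c(O)c3c2=O)c1O | target

## Step count and least certain steps

Total: 15 steps. Longest linear sequence: 11 steps (steps 1 to 6, then 11 to 15); the ring B branch (steps 7 to 10) joins at step 11.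

Step 14 (key step). The acylium ion draws on the lone pair of O1, which lowers the nucleophilicity of ring A, so the closure may be slow. Trifluoroacetylation of ring A or of C5' of ring B, acidolysis of the tertiary acetate, or addition of acid to the prenyl alkene could then overtake it. The fallback reverses the polarity at the same bond; it sets out from 8 and 14 and returns at 22. Phenol 8 is brominated once ortho to the hydroxyl (NBS, CH2Cl2, −78 °C) to 2-bromo-4-(3-hydroxy-3-methylbutyl)-3,5-bis(prop-2-enyloxy)phenol F1. F1 is joined to 14 as in step 11 to give ethyl (Z)-3-[2-bromo-4-(3-hydroxy-3-methylbutyl)-3,5-bis(prop-2-enyloxy)phenoxy]-2-[3-(3-methylbut-2-enyl)-2,4-bis(prop-2-enyloxy)phenyl]prop-2-enoate F2. The tertiary hydroxyl of F2 is deprotonated with NaH, and bromine–lithium exchange with t-BuLi in THF at −95 °C lets the aryllithium attack the ester carbonyl (Parham-type cyclisation). This gives 6-(3-hydroxy-3-methylbutyl)-3-[3-(3-methylbut-2-enyl)-2,4-bis(prop-2-enyloxy)phenyl]-5,7-bis(prop-2-enyloxy)chromen-4-one F3. Pd(PPh3)4 with K2CO3 in methanol then gives 22 directly, so steps 12 to 14 and the acetate are not needed. This closure needs the Z isomer, since nothing equilibrates the alkene under anionic conditions.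

Step 1. The acidity difference between the hydroxyls is moderate, so sulfonylation at an ortho hydroxyl or twice may lower the selectivity. The fallback differentiates the oxygens stepwise; it sets out from 1 and returns at 4. Two equivalents of MOMCl with i-Pr2NEt leave only the chelated hydroxyl free, giving 2-hydroxy-4,6-bis(methoxymethoxy)benzaldehyde F4. Allyl bromide and K2CO3 give 2,4-bis(methoxymethoxy)-6-(prop-2-enyloxy)benzaldehyde F5. HCl in methanol removes the acetals to give 2,4-dihydroxy-6-(prop-2-enyloxy)benzaldehyde F6. In F6 one hydroxyl is chelated and the para one is free, a pattern whose para-selective tosylation (TsCl, K2CO3, acetone) is dependable, and it gives 4-formyl-3-hydroxy-5-(prop-2-enyloxy)phenyl 4-methylbenzenesulfonate F7. A second allylation gives 4.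

Step 7. Regioselectivity is poor: alkylation at C5, at oxygen, or twice competes with alkylation at C3. The fallback delivers the prenyl group by rearrangement; it sets out from 9 and returns at 11. The free 4-hydroxyl is etherified with 3-chloro-3-methylbut-1-yne (DBU, CuCl2 cat., MeCN, 0 °C) to give 2-hydroxy-4-(2-methylbut-3-yn-2-yloxy)benzaldehyde F8. Semihydrogenation (H2, Pd/CaCO3 poisoned with Pb(OAc)2, quinoline) gives 2-hydroxy-4-(2-methylbut-3-en-2-yloxy)benzaldehyde F9. Heating F9 in N,N-diethylaniline at about 130 °C brings about a [3,3] Claisen rearrangement, expected mainly to C3 because the chelated hydroxy aldehyde fixes the double-bond character between C3 and C4, and this gives 11.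

Step 9. Hydride shift in place of aryl shift would give the β-keto ester, and the acid may react at the prenyl alkene. The fallback is a classical homologation followed by formylation; it sets out from 12 and returns at 13. Wittig reaction with the ylide from (methoxymethyl)triphenylphosphonium chloride and KOt-Bu gives 1-[(E)-2-methoxyethenyl]-3-(3-methylbut-2-enyl)-2,4-bis(prop-2-enyloxy)benzene F10, expected as an E/Z mixture. Mild hydrolysis (TsOH cat., acetone/H2O) gives 2-[3-(3-methylbut-2-enyl)-2,4-bis(prop-2-enyloxy)phenyl]acetaldehyde F11. Oxidation with NaClO2 and NaH2PO4 in the presence of 2-methylbut-2-ene gives 2-[3-(3-methylbut-2-enyl)-2,4-bis(prop-2-enyloxy)phenyl]acetic acid F12. EtI and K2CO3 give ethyl 2-[3-(3-methylbut-2-enyl)-2,4-bis(prop-2-enyloxy)phenyl]acetate F13. Claisen formylation with NaH and ethyl formate gives 13.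

Step 11. The phenoxide may attack sulfur, which transfers the sulfonyl group back to the phenol, or it may react through a ring carbon. The fallback replaces addition–elimination by a copper-catalysed C–O coupling; it sets out from 13 and 8 and returns at 15. Enol 13 is converted with Ph3PBr2 and Et3N in CH2Cl2 into ethyl (Z)-3-bromo-2-[3-(3-methylbut-2-enyl)-2,4-bis(prop-2-enyloxy)phenyl]prop-2-enoate F14. F14 is coupled with 8 under CuI, N,N-dimethylglycine and Cs2CO3 in dioxane at 90 °C (Ullmann-type vinylation of a phenol, with retention at the alkene) to give 15.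

## Further compounds

F1 | step 14 | 2-bromo-4-(3-hydroxy-3-methylbutyl)-3,5-bis(prop-2-enyloxy)phenol | CC(C)(O)CCc1c(OCC=C)cc(O)c(Br)c1OCC=C
F2 | step 14 | ethyl (Z)-3-[2-bromo-4-(3-hydroxy-3-methylbutyl)-3,5-bis(prop-2-enyloxy)phenoxy]-2-[3-(3-methylbut-2-enyl)-2,4-bis(prop-2-enyloxy)phenyl]prop-2-enoate | C=CCOc1cc(O/C=C(/c2ccc(OCC=C)c(CC=C(C)C)c2OCC=C)C(=O)OCC)c(Br)c(OCC=C)c1CCC(C)(C)O
F3 | step 14 | 6-(3-hydroxy-3-methylbutyl)-3-[3-(3-methylbut-2-enyl)-2,4-bis(prop-2-enyloxy)phenyl]-5,7-bis(prop-2-enyloxy)chromen-4-one | C=CCOc1cc2occ(-c3ccc(OCC=C)c(CC=C(C)C)c3OCC=C)c(=O)c2c(OCC=C)c1CCC(C)(C)O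
F4 | step 1 | 2-hydroxy-4,6-bis(methoxymethoxy)benzaldehyde | COCOc1cc(O)c(C=O)c(OCOC)c1
F5 | step 1 | 2,4-bis(methoxymethoxy)-6-(prop-2-enyloxy)benzaldehyde | COCOc1cc(OCC=C)c(C=O)c(OCOC)c1
F6 | step 1 | 2,4-dihydroxy-6-(prop-2-enyloxy)benzaldehyde | O=Cc1c(O)cc(O)cc1OCC=C
F7 | step 1 | 4-formyl-3-hydroxy-5-(prop-2-enyloxy)phenyl 4-methylbenzenesulfonate | O=Cc1c(O)cc(OS(=O)(=O)c2ccc(C)cc2)cc1OCC=C
F8 | step 7 | 2-hydroxy-4-(2-methylbut-3-yn-2-yloxy)benzaldehyde | C#CC(C)(C)Oc1ccc(C=O)c(O)c1
F9 | step 7 | 2-hydroxy-4-(2-methylbut-3-en-2-yloxy)benzaldehyde | C=CC(C)(C)Oc1ccc(C=O)c(O)c1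
F10 | step 9 | 1-[(E)-2-methoxyethenyl]-3-(3-methylbut-2-enyl)-2,4-bis(prop-2-enyloxy)benzene | CO/C=C/c1ccc(OCC=C)c(CC=C(C)C)c1OCC=C
F11 | step 9 | 2-[3-(3-methylbut-2-enyl)-2,4-bis(prop-2-enyloxy)phenyl]acetaldehyde | O=CCc1ccc(OCC=C)c(CC=C(C)C)c1OCC=C
F12 | step 9 | 2-[3-(3-methylbut-2-enyl)-2,4-bis(prop-2-enyloxy)phenyl]acetic acid | OC(=O)Cc1ccc(OCC=C)c(CC=C(C)C)c1OCC=C
F13 | step 9 | ethyl 2-[3-(3-methylbut-2-enyl)-2,4-bis(prop-2-enyloxy)phenyl]acetate | CCOC(=O)Cc1ccc(OCC=C)c(CC=C(C)C)c1OCC=C
F14 | step 11 | ethyl (Z)-3-bromo-2-[3-(3-methylbut-2-enyl)-2,4-bis(prop-2-enyloxy)phenyl]prop-2-enoate | Br/C=C(/c1ccc(OCC=C)c(CC=C(C)C)c1OCC=C)C(=O)OCC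
A1 | alternative 1 | 3-[2,4-bis(methoxymethoxy)-3-(3-methylbut-2-enyl)phenyl]-5,7-dihydroxy-6-(3-hydroxy-3-methylbutyl)chromen-4-one | CC(C)=CCc1c(OCOC)ccc(-c2coc3cc(O)c(CCC(C)(C)O)c(O)c3c2=O)c1OCOC
A2 | alternative 1 | methyl 5-[2,4-bis(methoxymethoxy)-3-(3-methylbut-2-enyl)phenyl]-2-methyl-4-oxopyran-3-carboxylate | COC(=O)c1c(C)occ(-c2ccc(OCOC)c(CC=C(C)C)c2OCOC)c1=O
A3 | alternative 1 | 6,6-dimethyltetrahydropyran-2-one | CC1(C)CCCC(=O)O1
A4 | alternative 2 | 3-[2-hydroxy-3-(3-methylbut-2-enyl)-4-(triisopropylsilyloxy)phenyl]-5,7-bis(methoxymethoxy)-6-[3-(methoxymethoxy)-3-methylbutyl]chromen-4-one | CC(C)=CCc1c(O[Si](C(C)C)(C(C)C)C(C)C)ccc(-c2coc3cc(OCOC)c(CCC(C)(C)OCOC)c(OCOC)c3c2=O)c1O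
A5 | alternative 2 | (E)-1-diazo-4-[5,7-bis(methoxymethoxy)-6-[3-(methoxymethoxy)-3-methylbutyl]-4-oxochromen-3-yl]but-3-en-2-one | [N-]=[N+]=CC(=O)/C=C/c1coc2cc(OCOC)c(CCC(C)(C)OCOC)c(OCOC)c2c1=O
A6 | alternative 2 | triisopropyl(5-methylhex-4-en-1-ynoxy)silane | CC(C)=CCC#CO[Si](C(C)C)(C(C)C)C(C)C
A7 | alternative 3 | 3-[2,4-bis(methoxymethoxy)-3-(3-methylbut-2-enyl)phenyl]-6-(3-hydroxy-3-methylbutyl)-5,7-bis(methoxymethoxy)chromen-4-one | COCOc1cc2occ(-c3ccc(OCOC)c(CC=C(C)C)c3OCOC)c(=O)c2c(OCOC)c1CCC(C)(C)O
A8 | alternative 3 | (Z)-1-[2-bromo-5-(3-hydroxy-3-methylbutyl)-4,6-bis(methoxymethoxy)phenyl]-3-hydroxy-2-[2,4-bis(methoxymethoxy)-3-(3-methylbut-2-enyl)phenyl]prop-2-en-1-one | O/C=C(/c1ccc(OCOC)c(CC=C(C)C)c1OCOC)C(=O)c1c(Br)cc(OCOC)c(CCC(C)(C)O)c1OCOC
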